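Saturday's flask repeats Friday's, with the same substrate under the same held gas, but at 20 °C instead of 50 °C, and we ask what the cooling does to the share of target.

    tight pair ⇌ loose pair (K1 = 1.6, k1 = 5.3 s⁻¹, Ea1 = 70.0 kJ mol⁻¹, ΔH1 = 12.0 kJ mol⁻¹)
    loose pair → side product (k2 = 0.044 s⁻¹, Ea2 = 82.0 kJ mol⁻¹)
    reagent + tight pair → target (k3 = 4.6 × 10⁵ M⁻¹ s⁻¹, Ea3 = 15.0 kJ mol⁻¹)
    gas ⇌ reagent, rate k4*(csat - [reagent]) (k4 = 0.44 s⁻¹, csat = 1.7 mM)
    substrate ⇌ tight pair (K5 = 0.090, k5 = 0.070 s⁻¹, Ea5 = 85.0 kJ mol⁻¹, ΔH5 = −54.0 kJ mol⁻¹)
    reagent + loose pair → isomer of the product (k6 = 1.0 × 10⁶ M⁻¹ s⁻¹, Ea6 = 9.00 kJ mol⁻¹)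
    (constants at 50 °C)

- Saturday's: substrate 20 mM; gas 1.7 mM (held); temperature 20 °C; time 12 s
- Friday's: substrate 20 mM; gas 1.7 mM (held); temperature 50 °C; time 12 s

- the best flask by share of target in all that became target or isomer of the product or side product; "all alike" if 1.5 percentage points covers them all (Saturday's / Friday's / all alike)
- share of target in all that became target or isomer of the product or side product, Saturday's
- share of target in all that became target or isomer of the product or side product, Friday's

- at the start none of reagent is dissolved
- the constants hold at 50 °C; other temperatures follow from the activation energies and enthalpies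

Each target and each isomer of the product costs one reagent, and the gas pays for reagent at a rate that is highest while [reagent] is zero. Over 12 s that gives a budget, k4·csat·t as a part of the charge. Against it stands a demand: the forward rate of step 5 is first order in substrate, so integrating it gives one minus exp(−k5·t) as the part of the charge sent on, with the return step ignored. Our small table:

Saturday's: k5 0.00275 s⁻¹, demand 3.24%, budget 44.9%, ratio 0.0723.

Friday's: k5 0.070 s⁻¹, demand 56.8%, budget 44.9%, ratio 1.27.

We call demand over budget the reagent account. The budget column is the same in both rows, and the demand of Friday's is larger than that of Saturday's.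

Saturday's row reads below one, so we let [reagent] rise toward csat and stand near it. The tight pair then loosens at 0.368 s⁻¹ and is trapped at 442 s⁻¹, far faster than it loosens, which gives an estimated share of 99.9%.

Friday's row reads above one, so reagent is the limiting reagent of that flask, and target and isomer together should stand near the budget. Where the two pairs sit at equilibrium, with side product set aside, the share is k3/(k3+k6·K1). Reagent takes up loose pair with a larger constant than tight pair, and loose pair is fed from tight pair, so we expect [loose pair]/[tight pair] to stay under K1 and commit to Friday's share lying above 22.3%, and we expect the better flask to be Saturday's.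

The forecast says Saturday's, with 99.9% (99.5% to 100%) for Saturday's and 36% (28% to 45%) for Friday's, holding for the hot flask that “reagent is starved, the tight and loose pairs approach equilibrium”. For Friday's our reckoning gives a floor, and the forecast gives a figure with a range, so the two are different statements.

The simulation gives Saturday's, with 99.8% against 30.9%, so the forecast's Friday's figure stands 5.1 percentage points high. At 12.0 s Friday's flask holds 0.00418 mM of reagent, Saturday's 1.57 mM. Friday's account stands at 1.27, and in that flask target and isomer together come to 44.8%, level with the budget of 44.9%.

For the neighbour, like Saturday's but at 45 °C, k5 becomes 0.0426 s⁻¹ and the demand 40.0%, so the account is 0.891, just under one, and we expect a thinned [reagent] but no starvation. Computed, that flask ends with 0.407 mM of reagent, target 32.5%, isomer of the product 6.91%, and a share of 82.5%.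

The numbers of this flask are made up; the result is computed.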